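The route disconnects the pyridone ring at C2–C3. The vicinal C3 methoxy and C4 carbonyl oxygens, with C4 bonded to C4a and N1 to C8a of the unsubstituted benzo ring, are the C2/C3 dicarbonyl, nitrogen and arene of isatin. In one operation, methoxide opens the lactam of an N-(2-oxoalkyl)isatin and the N-methylene enolate recloses onto the glyoxylate ester. This forms C2–C3 and the 3-hydroxy-4-quinolone, with the whole side chain attached through a C1′ ketone. The precursor is isatin N-alkylated by a C14 chloromethyl ketone whose distal (C12′) ketone is masked as a dioxolane, so that later Wolff–Kishner removal of the C1′ oxygen is unambiguous.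

Key step: step 5

Assumption: the target has no stereocentre and is achiral, so no step has to set or preserve configuration.

Design remark: the chain ends are differentiated from the start (half-ester of dodecanedioic acid), which avoids statistical monofunctionalisation of a symmetrical diketone. The C12′ ketone travels as a dioxolane for two reasons: ionic hydrogenation is not credible for an acyl group on an electron-poor, acid-protonated quinolone, and a free methyl ketone would not survive a hydrazone-based deoxygenation.

Step 1
Reactants: 1 dodecanedioic acid monomethyl ester (12-methoxy-12-oxododecanoic acid)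
Product: 3 methyl 12-oxotridecanoate, via methyl 12-chloro-12-oxododecanoate 2 (not isolated)
Conditions: (COCl)2, DMF (cat.), CH2Cl2, 0 °C → rt, evaporate; then MeMgBr (1.05 equiv), Fe(acac)3 (3 mol %), THF, −78 °C
Reagents that add atoms: methylmagnesium bromide, C[Mg]Br
Why: Acid chloride formation followed by iron-catalysed cross-coupling of the acid chloride with the Grignard reagent at −78 °C should stop at the methyl ketone and leave the methyl ester untouched.

Step 2
Reactants: 3 methyl 12-oxotridecanoate
Product: 4 methyl 11-(2-methyl-1,3-dioxolan-2-yl)undecanoate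
Conditions: HOCH2CH2OH (1.2 equiv), TsOH·H2O (cat.), toluene, reflux, Dean–Stark
Reagents that add atoms: ethylene glycol, OCCO
Why: Acid-catalysed ketalisation with azeotropic removal of water masks the methyl ketone as a dioxolane that is stable to every basic step that follows, and the small excess of glycol limits transesterification.

Step 3
Reactants: 4 methyl 11-(2-methyl-1,3-dioxolan-2-yl)undecanoate
Product: 6 1-chloro-12-(2-methyl-1,3-dioxolan-2-yl)dodecan-2-one, via lithium 1-chloro-2-methoxy-12-(2-methyl-1,3-dioxolan-2-yl)dodecan-2-olate 5 (not isolated)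
Conditions: ICH2Cl (1.4 equiv), MeLi·LiBr (1.3 equiv, added dropwise), THF/Et2O, −78 °C; AcOH/THF quench at −78 °C, then aq. NaHCO3
Reagents that add atoms: chloroiodomethane, ClCI
Why: Iodine–lithium exchange generates chloromethyllithium in the presence of the ester (carbenoid chloromethylation of an ester), and the tetrahedral alkoxide 5 persists at −78 °C and releases the chloromethyl ketone only on the cold acidic quench, which prevents a second addition.

Step 4
Reactants: 6 1-chloro-12-(2-methyl-1,3-dioxolan-2-yl)dodecan-2-one; 7 isatin
Product: 8 1-[12-(2-methyl-1,3-dioxolan-2-yl)-2-oxododecyl]indoline-2,3-dione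
Conditions: K2CO3 (1.3 equiv), dry DMF, rt → 50 °C
Reagents that add atoms: none
Why: SN2 N-alkylation of the isatin anion by the reactive α-chloroketone under carbonate conditions favours N- over O-alkylation and is too mild to trigger Darzens or aldol chemistry at C3.

Step 5
Reactants: 8 1-[12-(2-methyl-1,3-dioxolan-2-yl)-2-oxododecyl]indoline-2,3-dione
Product: 10 3-hydroxy-2-[11-(2-methyl-1,3-dioxolan-2-yl)undecanoyl]quinolin-4(1H)-one, via methyl 2-(2-{[12-(2-methyl-1,3-dioxolan-2-yl)-2-oxododecyl]amino}phenyl)-2-oxoacetate 9 (not isolated)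
Conditions: NaOMe (3 equiv, anhydrous), MeOH, 0 °C → reflux; then AcOH to pH 6, 0 °C
Reagents that add atoms: none
Why: Methoxide adds to the C2 lactam carbonyl of 8 (activated by the adjacent C3 ketone) and opens the five-membered ring to the methyl arylglyoxylate 9, whose aryl ketone is deactivated as a vinylogous amide by the ortho NHR group while the ester carbonyl stays activated by that ketone. Reversible deprotonation of the N–CH2–C(=O) methylene gives the enolate that attacks the ester carbonyl in a 6-(enolexo)-exo-trig Dieckmann closure, forming C2–C3; loss of methoxide and enolisation give the aromatic 3-hydroxy-4-quinolone, which methoxide deprotonates irreversibly. The closest known reaction is the alkoxide-induced ring expansion of N-(acylmethyl)isatins and isatin-N-acetic esters, the isatin counterpart of the Gabriel–Colman rearrangement. No stereocentre is formed. The step needs enolisation on the N–CH2 side rather than the C3 side of the chain ketone (the C3 enolate could only close 7- or 8-membered rings) and acylation rather than 5-exo aldol onto the aryl ketone followed by dehydration to an indole; strictly anhydrous methoxide keeps the electrophile an ester and not a carboxylate, and only the six-membered closure ends in an irreversible deprotonation. The dioxolane is inert to methoxide, so the distal carbonyl takes no part.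

Step 6
Reactants: 10 3-hydroxy-2-[11-(2-methyl-1,3-dioxolan-2-yl)undecanoyl]quinolin-4(1H)-one
Product: 11 3-methoxy-2-[11-(2-methyl-1,3-dioxolan-2-yl)undecanoyl]quinolin-4(1H)-one
Conditions: MeI (1.05 equiv), K2CO3 (1.2 equiv), DMF, 0 °C → rt
Reagents that add atoms: iodomethane, CI
Why: Williamson-type O-methylation should be selective because the 3-OH is an enol conjugated to the C1′ ketone (a vinylogous acid) and far more acidic than N1–H, so one equivalent of base and electrophile alkylates O3.

Step 7
Reactants: 11 3-methoxy-2-[11-(2-methyl-1,3-dioxolan-2-yl)undecanoyl]quinolin-4(1H)-one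
Product: 13 3-methoxy-2-[11-(2-methyl-1,3-dioxolan-2-yl)undecyl]quinolin-4(1H)-one, via 2-[1-hydrazinylidene-11-(2-methyl-1,3-dioxolan-2-yl)undecyl]-3-methoxyquinolin-4(1H)-one 12 (not isolated)
Conditions: N2H4·H2O (5 equiv), KOH (4 equiv), diethylene glycol, 130 °C; then distil off H2O/N2H4, 195 °C, N2
Reagents that add atoms: none
Why: Wolff–Kishner reduction (Huang-Minlon modification) should act only at C1′, because C4 is a vinylogous amide that forms no hydrazone and C12′ is masked as the base-stable dioxolane, so loss of N2 from hydrazone 12 leaves the C1′ methylene.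

Step 8
Reactants: 13 3-methoxy-2-[11-(2-methyl-1,3-dioxolan-2-yl)undecyl]quinolin-4(1H)-one
Product: 14 3-methoxy-2-(12-oxotridecyl)quinolin-4(1H)-one
Conditions: 1 M aq. HCl, THF, rt; aq. NaHCO3 work-up
Reagents that add atoms: water, O
Why: Acid-catalysed hydrolysis of the dioxolane (ketal deprotection) liberates the C12′ methyl ketone, and the methyl ether and quinolone are stable to dilute acid at room temperature.

Compound list
1 | dodecanedioic acid monomethyl ester (12-methoxy-12-oxododecanoic acid) | COC(=O)CCCCCCCCCCC(=O)O | starting material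
2 | methyl 12-chloro-12-oxododecanoate | COC(=O)CCCCCCCCCCC(=O)Cl | intermediate (not isolated)
3 | methyl 12-oxotridecanoate | COC(=O)CCCCCCCCCCC(C)=O | intermediate
4 | methyl 11-(2-methyl-1,3-dioxolan-2-yl)undecanoate | COC(=O)CCCCCCCCCCC1(C)OCCO1 | intermediate
5 | lithium 1-chloro-2-methoxy-12-(2-methyl-1,3-dioxolan-2-yl)dodecan-2-olate | [Li+].[O-]C(CCl)(OC)CCCCCCCCCCC1(C)OCCO1 | intermediate (not isolated)
6 | 1-chloro-12-(2-methyl-1,3-dioxolan-2-yl)dodecan-2-one | ClCC(=O)CCCCCCCCCCC1(C)OCCO1 | intermediate
7 | isatin (indoline-2,3-dione) | O=C1Nc2ccccc2C1=O | starting material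
8 | 1-[12-(2-methyl-1,3-dioxolan-2-yl)-2-oxododecyl]indoline-2,3-dione | O=C1C(=O)N(CC(=O)CCCCCCCCCCC3(C)OCCO3)c2ccccc12 | intermediate (key-step precursor)
9 | methyl 2-(2-{[12-(2-methyl-1,3-dioxolan-2-yl)-2-oxododecyl]amino}phenyl)-2-oxoacetate | COC(=O)C(=O)c1ccccc1NCC(=O)CCCCCCCCCCC2(C)OCCO2 | intermediate (not isolated)
10 | 3-hydroxy-2-[11-(2-methyl-1,3-dioxolan-2-yl)undecanoyl]quinolin-4(1H)-one | O=C(CCCCCCCCCCC3(C)OCCO3)c1[nH]c2ccccc2c(=O)c1O | intermediate (key-step product)
11 | 3-methoxy-2-[11-(2-methyl-1,3-dioxolan-2-yl)undecanoyl]quinolin-4(1H)-one | COc1c(C(=O)CCCCCCCCCCC3(C)OCCO3)[nH]c2ccccc2c1=O | intermediate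
12 | 2-[1-hydrazinylidene-11-(2-methyl-1,3-dioxolan-2-yl)undecyl]-3-methoxyquinolin-4(1H)-one | COc1c(C(=NN)CCCCCCCCCCC3(C)OCCO3)[nH]c2ccccc2c1=O | intermediate (not isolated)
13 | 3-methoxy-2-[11-(2-methyl-1,3-dioxolan-2-yl)undecyl]quinolin-4(1H)-one | COc1c(CCCCCCCCCCCC3(C)OCCO3)[nH]c2ccccc2c1=O | intermediate
14 | 3-methoxy-2-(12-oxotridecyl)quinolin-4(1H)-one | COc1c(CCCCCCCCCCCC(C)=O)[nH]c2ccccc2c1=O | target

Total step count: 8. Longest linear sequence: 8 steps (1 → 14; isatin 7 enters at step 4).

Steps most likely to fail

Step 5 (ring expansion). After lactam opening, the N–CH2 enolate may add to the aryl ketone and the aldol adduct may dehydrate irreversibly to an indole. Traces of hydroxide may also saponify the glyoxylate ester, so that no acyl electrophile remains. The fallback sets out from isatin 7 and ester 4 and returns at 11. It performs the ring expansion on the ester-activated substrate and attaches the chain afterwards. N-alkylation of 7 with methyl bromoacetate (K2CO3, DMF) should give methyl 2-(2,3-dioxoindolin-1-yl)acetate F1, whose N-methylene is flanked by an ester and has no second enolisable side. NaOMe in MeOH should expand it to methyl 3-hydroxy-4-oxo-1,4-dihydroquinoline-2-carboxylate F2. O-methylation (MeI, K2CO3, DMF) should give methyl 3-methoxy-4-oxo-1,4-dihydroquinoline-2-carboxylate F3. Crossed Claisen condensation of N-deprotonated F3 (LiHMDS) with the lithium enolate of 4 (excess LDA, THF, −78 → 0 °C) should give the racemic β-keto ester methyl 2-[(3-methoxy-4-oxo-1,4-dihydroquinolin-2-yl)carbonyl]-11-(2-methyl-1,3-dioxolan-2-yl)undecanoate F4. Krapcho dealkoxycarbonylation (LiCl, wet DMSO, 140 °C) then removes the ester carbon and gives 11.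

Step 7 (Wolff–Kishner). Hydrazone formation at the hindered C1′ ketone, which is conjugated to the C3 methoxy group, may be slow. In hot KOH the 3-methoxy group may be lost by nucleophilic demethylation or displaced by the hydrazone nitrogen. The fallback sets out from 11 and returns at 13 by radical deoxygenation. NaBH4 (MeOH, 0 °C) should reduce only the C1′ ketone to the racemic carbinol 2-[1-hydroxy-11-(2-methyl-1,3-dioxolan-2-yl)undecyl]-3-methoxyquinolin-4(1H)-one F5. 1,1′-Thiocarbonyldiimidazole (DMAP cat., THF, reflux) should convert it into O-[1-(3-methoxy-4-oxo-1,4-dihydroquinolin-2-yl)-11-(2-methyl-1,3-dioxolan-2-yl)undecyl] 1H-imidazole-1-carbothioate F6. Bu3SnH/AIBN (toluene, 110 °C, Barton–McCombie) should cleave the C1′–O bond through the ring-stabilised radical and give 13.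

Step 3 (chloromethylation). The tetrahedral adduct may collapse before the quench and take up a second carbenoid, or the carbenoid may decompose before it is trapped. The fallback sets out from 4 and returns at 6 through an acyl donor that gives a chelated adduct. MeNH(OMe)·HCl with i-PrMgCl (THF, −20 °C) should convert 4 into N-methoxy-N-methyl-11-(2-methyl-1,3-dioxolan-2-yl)undecanamide F7. ICH2Cl/MeLi·LiBr (THF, −78 °C) then adds once to F7, and the adduct releases 6 only on work-up.

Further compounds
F1 | step 5 | methyl 2-(2,3-dioxoindolin-1-yl)acetate | COC(=O)CN1C(=O)C(=O)c2ccccc12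
F2 | step 5 | methyl 3-hydroxy-4-oxo-1,4-dihydroquinoline-2-carboxylate | COC(=O)c1[nH]c2ccccc2c(=O)c1O
F3 | step 5 | methyl 3-methoxy-4-oxo-1,4-dihydroquinoline-2-carboxylate | COC(=O)c1[nH]c2ccccc2c(=O)c1OC
F4 | step 5 | methyl 2-[(3-methoxy-4-oxo-1,4-dihydroquinolin-2-yl)carbonyl]-11-(2-methyl-1,3-dioxolan-2-yl)undecanoate (racemic) | COC(=O)C(CCCCCCCCCC3(C)OCCO3)C(=O)c1[nH]c2ccccc2c(=O)c1OC
F5 | step 7 | 2-[1-hydroxy-11-(2-methyl-1,3-dioxolan-2-yl)undecyl]-3-methoxyquinolin-4(1H)-one (racemic) | COc1c(C(O)CCCCCCCCCCC3(C)OCCO3)[nH]c2ccccc2c1=O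
F6 | step 7 | O-[1-(3-methoxy-4-oxo-1,4-dihydroquinolin-2-yl)-11-(2-methyl-1,3-dioxolan-2-yl)undecyl] 1H-imidazole-1-carbothioate (racemic) | COc1c(C(OC(=S)n4ccnc4)CCCCCCCCCCC3(C)OCCO3)[nH]c2ccccc2c1=O
F7 | step 3 | N-methoxy-N-methyl-11-(2-methyl-1,3-dioxolan-2-yl)undecanamide | CON(C)C(=O)CCCCCCCCCCC1(C)OCCO1
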